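The route rests on cutting C9–C10, the bond between the two allylic carbons of the C19=C8–C9–C10–C11=C12 1,5-diene inside the 14-membered carbocycle. In one operation the key step alkylates a C10 phenylsulfonyl carbanion with the C9 allylic bromide of the same chain and closes the ring. C1 (from (S)-limonene), C2 (proline aminoxylation) and C7 (asymmetric Morita–Baylis–Hillman reaction) are set beforehand. The seco precursor is the open C10–C14–C1–C9 chain with the C10 sulfone, the C9 bromide, a PMB ether at C7 and TBS ethers at C2 and C18. O7 and O9 travel as one p-methoxybenzylidene acetal, so a single reductive opening frees only C9–OH.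

Key step: step 21

Numbering (cembrane): C1 is the ring CH bearing the isopropenyl group (C15–C17), C2 the CH–OAc, C3=C4 with C18 on C4, C7 the CH–OH, C8 carries the exocyclic C19H2, C11=C12 with C20 on C12. The target and both key-step compounds were checked as (1R,2S,7R), 3E, 11E; (S)-limonene maps onto C1 as R. TBS = tert-butyldimethylsilyl, PMB = 4-methoxybenzyl.

Assumption: β-isocupreidine (one step from quinidine, also sold) is used as a bought catalyst; 14, 15 and 21 are catalogue compounds.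

Step 1
Reactants: 1 (S)-limonene
Product: 3 (3S)-6-oxo-3-(prop-1-en-2-yl)heptanal, via limonene oxide 2 (not isolated)
Conditions: mCPBA (1.0 equiv), CH2Cl2, 0 °C; then H5IO6, THF/H2O, 0 °C → rt
Reagents that add atoms: 3-chloroperoxybenzoic acid (mCPBA), O=C(OO)c1cccc(Cl)c1; water, O
Why: Prilezhaev epoxidation takes the electron-rich trisubstituted ring alkene in preference to the isopropenyl group, and periodic acid then opens the epoxide and cleaves the resulting glycol to the keto aldehyde without touching the existing stereocentre.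

Step 2
Reactants: 3 (3S)-6-oxo-3-(prop-1-en-2-yl)heptanal
Product: 4 (5S)-7-hydroxy-5-(prop-1-en-2-yl)heptan-2-one
Conditions: NaBH4 (0.3 equiv), EtOH/CH2Cl2 (3:7), −78 °C
Reagents that add atoms: none
Why: Chemoselective borohydride reduction, since at −78 °C the aldehyde is reduced much faster than the methyl ketone.

Step 3
Reactants: 4 (5S)-7-hydroxy-5-(prop-1-en-2-yl)heptan-2-one
Product: 5 (5S)-7-[(tert-butyldimethylsilyl)oxy]-5-(prop-1-en-2-yl)heptan-2-one
Conditions: TBSCl, imidazole, DMF, rt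
Reagents that add atoms: tert-butyldimethylsilyl chloride (TBSCl), CC(C)(C)[Si](C)(C)Cl
Why: Standard silylation of a primary alcohol gives an ether that withstands the amide bases and the organoaluminium reagent of the next two steps.

Step 4
Reactants: 5 (5S)-7-[(tert-butyldimethylsilyl)oxy]-5-(prop-1-en-2-yl)heptan-2-one
Product: 7 tert-butyldimethyl{[(3S)-3-(prop-1-en-2-yl)hept-6-yn-1-yl]oxy}silane, via enol phosphate 6 (not isolated)
Conditions: LiN(i-Pr)2 (1.05 equiv), THF, −78 °C; ClP(O)(OEt)2, −78 °C → rt; then LiN(i-Pr)2 (2.3 equiv), −78 °C → rt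
Reagents that add atoms: none
Why: Kinetic deprotonation at the methyl group, O-phosphorylation and base-induced elimination of the terminal enol phosphate (Negishi alkyne synthesis from methyl ketones) give the terminal alkyne, and the distant stereocentre carries no acidic hydrogen.

Step 5
Reactants: 7 tert-butyldimethyl{[(3S)-3-(prop-1-en-2-yl)hept-6-yn-1-yl]oxy}silane
Product: 9 (2E,6S)-8-[(tert-butyldimethylsilyl)oxy]-3-methyl-6-(prop-1-en-2-yl)oct-2-en-1-ol, via alkenylalane 8 (not isolated)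
Conditions: AlMe3 (2 equiv), Cp2ZrCl2 (0.25 equiv), CH2Cl2, 0 °C → rt; then n-BuLi, THF, −78 °C; (CH2O)n, −78 °C → rt
Reagents that add atoms: trimethylaluminium (AlMe3), C[Al](C)C; formaldehyde (as paraformaldehyde), C=O
Why: Zirconium-catalysed methylalumination (Negishi carboalumination) adds methyl and aluminium syn across the terminal alkyne with aluminium on the terminal carbon, which fixes the E-C11=C12 geometry, and the derived alanate is hydroxymethylated by formaldehyde with retention.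

Step 6
Reactants: 9 (2E,6S)-8-[(tert-butyldimethylsilyl)oxy]-3-methyl-6-(prop-1-en-2-yl)oct-2-en-1-ol
Product: 11 tert-butyldimethyl{[(3S,6E)-6-methyl-8-(phenylsulfonyl)-3-(prop-1-en-2-yl)oct-6-en-1-yl]oxy}silane, via allylic chloride 10 (not isolated)
Conditions: MsCl, LiCl, 2,4,6-collidine, DMF, 0 °C; then PhSO2Na, NaI (cat.), rt
Reagents that add atoms: sodium benzenesulfinate (PhSO2Na), [Na+].[O-]S(=O)c1ccccc1
Why: Mesylation with in situ chloride displacement gives the primary allylic chloride without transposition, and SN2 S-alkylation of the sulfinate at the unhindered primary carbon then gives the E-allylic sulfone.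

Step 7
Reactants: 11 tert-butyldimethyl{[(3S,6E)-6-methyl-8-(phenylsulfonyl)-3-(prop-1-en-2-yl)oct-6-en-1-yl]oxy}silane
Product: 12 (3S,6E)-6-methyl-8-(phenylsulfonyl)-3-(prop-1-en-2-yl)oct-6-en-1-ol
Conditions: CSA (10 mol%), MeOH/CH2Cl2, 0 °C → rt
Reagents that add atoms: none
Why: Acid-catalysed methanolysis removes the primary silyl ether under conditions that leave the allylic sulfone and both alkenes alone.

Step 8
Reactants: 12 (3S,6E)-6-methyl-8-(phenylsulfonyl)-3-(prop-1-en-2-yl)oct-6-en-1-ol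
Product: 13 (3S,6E)-6-methyl-8-(phenylsulfonyl)-3-(prop-1-en-2-yl)oct-6-enal
Conditions: Dess–Martin periodinane, NaHCO3, CH2Cl2, 0 °C → rt
Reagents that add atoms: none
Why: Dess–Martin oxidation gives the aldehyde under buffered conditions, and the stereocentre is β to the carbonyl so it cannot epimerise.

Step 9
Reactants: 14 3-[(tert-butyldimethylsilyl)oxy]propanal; 15 1,1,1,3,3,3-hexafluoropropan-2-yl acrylate
Product: 16 1,1,1,3,3,3-hexafluoropropan-2-yl (3R)-5-[(tert-butyldimethylsilyl)oxy]-3-hydroxy-2-methylidenepentanoate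
Conditions: β-isocupreidine (10 mol%), DMF, −55 °C
Reagents that add atoms: none
Why: Asymmetric Morita–Baylis–Hillman reaction in which the quinidine-derived amine adds to the activated fluorinated acrylate and its phenol hydrogen-bonds the betaine–aldehyde adduct, which should set the carbinol centre (C7) as R.

Step 10
Reactants: 16 1,1,1,3,3,3-hexafluoropropan-2-yl (3R)-5-[(tert-butyldimethylsilyl)oxy]-3-hydroxy-2-methylidenepentanoate
Product: 17 (3R)-5-[(tert-butyldimethylsilyl)oxy]-2-methylidenepentane-1,3-diol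
Conditions: i-Bu2AlH (4 equiv), CH2Cl2, −78 °C
Reagents that add atoms: none
Why: i-Bu2AlH reduces the activated acrylate ester by 1,2-addition to the allylic alcohol, leaving the 1,1-disubstituted alkene and the carbinol centre intact.

Step 11
Reactants: 17 (3R)-5-[(tert-butyldimethylsilyl)oxy]-2-methylidenepentane-1,3-diol
Product: 18 tert-butyl{2-[(2S,4R)-2-(4-methoxyphenyl)-5-methylidene-1,3-dioxan-4-yl]ethoxy}dimethylsilane
Conditions: 4-MeOC6H4CH(OMe)2, PPTS (cat.), CH2Cl2, rt
Reagents that add atoms: 4-methoxybenzaldehyde dimethyl acetal, COc1ccc(C(OC)OC)cc1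
Why: Acid-catalysed transacetalisation under thermodynamic control closes the six-membered acetal with the aryl group and the side chain both equatorial (cis), which sets the acetal carbon as S.

Step 12
Reactants: 18 tert-butyl{2-[(2S,4R)-2-(4-methoxyphenyl)-5-methylidene-1,3-dioxan-4-yl]ethoxy}dimethylsilane
Product: 19 2-[(2S,4R)-2-(4-methoxyphenyl)-5-methylidene-1,3-dioxan-4-yl]ethanol
Conditions: TBAF, THF, 0 °C → rt
Reagents that add atoms: none
Why: Fluoride-mediated desilylation frees the primary alcohol without touching the acid-labile acetal.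

Step 13
Reactants: 19 2-[(2S,4R)-2-(4-methoxyphenyl)-5-methylidene-1,3-dioxan-4-yl]ethanol
Product: 20 (2S,4R)-4-(2-iodoethyl)-2-(4-methoxyphenyl)-5-methylidene-1,3-dioxane
Conditions: I2, PPh3, imidazole, CH2Cl2, 0 °C → rt
Reagents that add atoms: iodine, II
Why: Appel-type iodination converts the primary alcohol into the iodide by SN2 displacement of the oxyphosphonium group under imidazole-buffered conditions that spare the acetal.

Step 14
Reactants: 20 (2S,4R)-4-(2-iodoethyl)-2-(4-methoxyphenyl)-5-methylidene-1,3-dioxane; 21 methyl (triphenylphosphoranylidene)acetate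
Product: 23 methyl 4-[(2S,4R)-2-(4-methoxyphenyl)-5-methylidene-1,3-dioxan-4-yl]-2-(triphenylphosphoranylidene)butanoate, via phosphonium iodide 22 (not isolated)
Conditions: 21 (2.1 equiv), EtOAc, reflux
Reagents that add atoms: none
Why: SN2 C-alkylation of the stabilised ylide by the primary iodide is followed by transylidation with a second equivalent of 21, whose phosphonium iodide precipitates from ethyl acetate and drives the equilibrium to the α-substituted ylide.

Step 15
Reactants: 13 (3S,6E)-6-methyl-8-(phenylsulfonyl)-3-(prop-1-en-2-yl)oct-6-enal; 23 methyl 4-[(2S,4R)-2-(4-methoxyphenyl)-5-methylidene-1,3-dioxan-4-yl]-2-(triphenylphosphoranylidene)butanoate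
Product: 25 methyl (2E,4S,5R,8E)-4-(anilinooxy)-2-{2-[(2S,4R)-2-(4-methoxyphenyl)-5-methylidene-1,3-dioxan-4-yl]ethyl}-8-methyl-10-(phenylsulfonyl)-5-(prop-1-en-2-yl)deca-2,8-dienoate, via aminoxy aldehyde 24 (not isolated)
Conditions: L-proline (20 mol%), PhNO (1.0 equiv), DMSO, rt; then 23, CH2Cl2, 0 °C → rt
Reagents that add atoms: nitrosobenzene, O=Nc1ccccc1
Why: Proline enamine catalysis (α-aminoxylation) delivers the nitroso oxygen to one enamine face through the carboxylic acid hydrogen bond and sets C2 under catalyst control (2R in the aldehyde, 2S in cembrane numbering), and the labile aminoxy aldehyde is trapped at once by E-selective Wittig olefination with the stabilised ylide, which builds E-C3=C4 with C18 as the ester carbon.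

Step 16
Reactants: 25 methyl (2E,4S,5R,8E)-4-(anilinooxy)-2-{2-[(2S,4R)-2-(4-methoxyphenyl)-5-methylidene-1,3-dioxan-4-yl]ethyl}-8-methyl-10-(phenylsulfonyl)-5-(prop-1-en-2-yl)deca-2,8-dienoate
Product: 26 methyl (2E,4S,5R,8E)-4-hydroxy-2-{2-[(2S,4R)-2-(4-methoxyphenyl)-5-methylidene-1,3-dioxan-4-yl]ethyl}-8-methyl-10-(phenylsulfonyl)-5-(prop-1-en-2-yl)deca-2,8-dienoate
Conditions: Zn, AcOH, THF, 0 °C → rt
Reagents that add atoms: none
Why: Dissolving-metal reduction cleaves the weak N–O bond of the O-alkyl N-aryl hydroxylamine to the free C2 alcohol, which cannot lactonise because it lies trans to the ester across the E-alkene.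

Step 17
Reactants: 26 methyl (2E,4S,5R,8E)-4-hydroxy-2-{2-[(2S,4R)-2-(4-methoxyphenyl)-5-methylidene-1,3-dioxan-4-yl]ethyl}-8-methyl-10-(phenylsulfonyl)-5-(prop-1-en-2-yl)deca-2,8-dienoate
Product: 27 (2E,4S,5R,8E)-2-{2-[(2S,4R)-2-(4-methoxyphenyl)-5-methylidene-1,3-dioxan-4-yl]ethyl}-8-methyl-10-(phenylsulfonyl)-5-(prop-1-en-2-yl)deca-2,8-diene-1,4-diol
Conditions: i-Bu2AlH (4 equiv), THF, −78 → −40 °C
Reagents that add atoms: none
Why: 1,2-Reduction of the enoate by i-Bu2AlH gives the C18 allylic alcohol, while the acetal survives because its reductive opening needs a non-coordinating solvent and a higher temperature.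

Step 18
Reactants: 27 (2E,4S,5R,8E)-2-{2-[(2S,4R)-2-(4-methoxyphenyl)-5-methylidene-1,3-dioxan-4-yl]ethyl}-8-methyl-10-(phenylsulfonyl)-5-(prop-1-en-2-yl)deca-2,8-diene-1,4-diol
Product: 28 (2E,4S,5R,8E)-1,4-bis[(tert-butyldimethylsilyl)oxy]-2-{2-[(2S,4R)-2-(4-methoxyphenyl)-5-methylidene-1,3-dioxan-4-yl]ethyl}-8-methyl-10-(phenylsulfonyl)-5-(prop-1-en-2-yl)deca-2,8-diene
Conditions: TBSOTf, 2,6-lutidine, CH2Cl2, −78 → 0 °C
Reagents that add atoms: tert-butyldimethylsilyl trifluoromethanesulfonate (TBSOTf), CC(C)(C)[Si](C)(C)OS(=O)(=O)C(F)(F)F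
Why: Silyl triflate with a hindered pyridine base silylates both the primary and the hindered secondary allylic alcohol without deprotonating the sulfone, which an alkoxide-based benzylation would not allow.

Step 19
Reactants: 28 (2E,4S,5R,8E)-1,4-bis[(tert-butyldimethylsilyl)oxy]-2-{2-[(2S,4R)-2-(4-methoxyphenyl)-5-methylidene-1,3-dioxan-4-yl]ethyl}-8-methyl-10-(phenylsulfonyl)-5-(prop-1-en-2-yl)deca-2,8-diene
Product: 29 (3R,6E,8S,9R,12E)-8-[(tert-butyldimethylsilyl)oxy]-6-{[(tert-butyldimethylsilyl)oxy]methyl}-3-[(4-methoxybenzyl)oxy]-12-methyl-2-methylidene-14-(phenylsulfonyl)-9-(prop-1-en-2-yl)tetradeca-6,12-dien-1-ol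
Conditions: i-Bu2AlH (5 equiv), CH2Cl2, −78 → 0 °C
Reagents that add atoms: none
Why: Regioselective reductive opening of the p-methoxybenzylidene acetal, in which the aluminium coordinates the less hindered primary oxygen O9, that C–O bond breaks and hydride quenches the oxocarbenium ion, so the PMB group stays on O7 and only C9–OH is set free.

Step 20
Reactants: 29 (3R,6E,8S,9R,12E)-8-[(tert-butyldimethylsilyl)oxy]-6-{[(tert-butyldimethylsilyl)oxy]methyl}-3-[(4-methoxybenzyl)oxy]-12-methyl-2-methylidene-14-(phenylsulfonyl)-9-(prop-1-en-2-yl)tetradeca-6,12-dien-1-ol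
Product: 30 seco bromide, the 1-bromo analogue of 29 (C9–Br, C10–SO2Ph, C7–OPMB, C2 and C18 OTBS)
Conditions: CBr4, PPh3, 2,6-lutidine, CH2Cl2, 0 °C
Reagents that add atoms: carbon tetrabromide, BrC(Br)(Br)Br
Why: Appel bromination turns the primary allylic alcohol into the bromide under near-neutral conditions, and because the CH2=C(R)CH2 unit has equivalent ends any allylic transposition gives the same compound.

Step 21
Reactants: 30 seco bromide (C9–Br, C10–SO2Ph)
Product: 31 (1R,2S,3E,7R,10RS,11E)-2,18-bis[(tert-butyldimethylsilyl)oxy]-7-[(4-methoxybenzyl)oxy]-10-(phenylsulfonyl)cembra-3,8(19),11,15-tetraene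
Conditions: KN(SiMe3)2 (1.5 equiv), THF, −78 → −20 °C, 30 added by syringe pump to a final concentration near 2 mM
Reagents that add atoms: none
Why: KN(SiMe3)2 removes a C10 proton to give the sulfonyl-stabilised allyl anion, which displaces bromide at C9 by intramolecular SN2; the closest known reaction type is the macrocyclising alkylation of allylic sulfone carbanions by allylic halides used for 14-membered terpenoid carbocycles. The 14-membered ring closes in the 14-exo-tet mode, with the bromide leaving outside the ring. C10 becomes a stereocentre that is not controlled and is erased in step 22, and no existing stereocentre is touched. Ring closure must beat oligomerisation, which slow addition at high dilution secures, and α-alkylation must beat γ-alkylation, which the charge localised next to sulfur and the unhindered primary bromide favour. Direct and transposed displacement give one product because the electrophilic unit C9H2–C8(=C19H2) has two equivalent CH2 termini. Silyl and PMB ethers are inert to the amide base.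

Step 22
Reactants: 31 macrocyclic C10 sulfone
Product: 32 (1R,2S,3E,7R,11E)-2,18-bis[(tert-butyldimethylsilyl)oxy]-7-[(4-methoxybenzyl)oxy]cembra-3,8(19),11,15-tetraene
Conditions: PdCl2(dppp) (10 mol%), LiBHEt3, THF, 0 °C
Reagents that add atoms: none
Why: Palladium-catalysed hydride desulfonylation, in which zerovalent palladium (formed from the divalent precatalyst by the hydride) ionises the allylic sulfone to a π-allyl complex and hydride is delivered to the less substituted C10 terminus, removes both C10 epimers and keeps E-C11=C12, while the allylic silyl and PMB ethers are too poor as leaving groups to ionise.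

Step 23
Reactants: 32 (1R,2S,3E,7R,11E)-2,18-bis[(tert-butyldimethylsilyl)oxy]-7-[(4-methoxybenzyl)oxy]cembra-3,8(19),11,15-tetraene
Product: 33 (1R,2S,3E,7R,11E)-7-[(4-methoxybenzyl)oxy]cembra-3,8(19),11,15-tetraene-2,18-diol
Conditions: TBAF, THF, rt → 40 °C
Reagents that add atoms: none
Why: Fluoride-mediated desilylation frees the C2 and C18 hydroxyls while the PMB ether at C7 stays.

Step 24
Reactants: 33 (1R,2S,3E,7R,11E)-7-[(4-methoxybenzyl)oxy]cembra-3,8(19),11,15-tetraene-2,18-diol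
Product: 34 (1R,2S,3E,7R,11E)-7-[(4-methoxybenzyl)oxy]cembra-3,8(19),11,15-tetraene-2,18-diyl diacetate
Conditions: Ac2O, pyridine, DMAP (cat.), CH2Cl2, rt
Reagents that add atoms: acetic anhydride, CC(=O)OC(C)=O
Why: DMAP-catalysed acylation converts both free allylic alcohols into acetates, and with C7 still masked no regiochemistry is at stake.

Step 25
Reactants: 34 (1R,2S,3E,7R,11E)-7-[(4-methoxybenzyl)oxy]cembra-3,8(19),11,15-tetraene-2,18-diyl diacetate
Product: 35 (1R,2S,3E,7R,11E)-7-hydroxycembra-3,8(19),11,15-tetraene-2,18-diyl diacetate (CNP0077636.1)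
Conditions: DDQ, CH2Cl2/pH 7 buffer, 0 °C → rt
Reagents that add atoms: none
Why: Oxidative PMB cleavage, in which DDQ abstracts the benzylic hydride of the electron-rich ether and water hydrolyses the oxocarbenium ion, frees the C7 alcohol under conditions that leave allylic acetates and isolated alkenes untouched.

Compound list
1 | (S)-limonene | CC1=CC[C@H](CC1)C(C)=C | starting material
2 | (4S)-limonene 1,2-oxide (cis/trans mixture) | CC12OC1C[C@H](CC2)C(C)=C | intermediate
3 | (3S)-6-oxo-3-(prop-1-en-2-yl)heptanal | O=CC[C@@H](C(C)=C)CCC(C)=O | intermediate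
4 | (5S)-7-hydroxy-5-(prop-1-en-2-yl)heptan-2-one | OCC[C@@H](C(C)=C)CCC(C)=O | intermediate
5 | (5S)-7-[(tert-butyldimethylsilyl)oxy]-5-(prop-1-en-2-yl)heptan-2-one | CC(C)(C)[Si](C)(C)OCC[C@@H](C(C)=C)CCC(C)=O | intermediate
6 | diethyl (5S)-7-[(tert-butyldimethylsilyl)oxy]-5-(prop-1-en-2-yl)hept-1-en-2-yl phosphate | CC(C)(C)[Si](C)(C)OCC[C@@H](C(C)=C)CCC(=C)OP(=O)(OCC)OCC | intermediate
7 | tert-butyldimethyl{[(3S)-3-(prop-1-en-2-yl)hept-6-yn-1-yl]oxy}silane | CC(C)(C)[Si](C)(C)OCC[C@@H](C(C)=C)CCC#C | intermediate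
8 | dimethyl{(1E,5S)-7-[(tert-butyldimethylsilyl)oxy]-2-methyl-5-(prop-1-en-2-yl)hept-1-en-1-yl}aluminium | CC(C)(C)[Si](C)(C)OCC[C@@H](C(C)=C)CC/C(C)=C/[Al](C)C | intermediate
9 | (2E,6S)-8-[(tert-butyldimethylsilyl)oxy]-3-methyl-6-(prop-1-en-2-yl)oct-2-en-1-ol | CC(C)(C)[Si](C)(C)OCC[C@@H](C(C)=C)CC/C(C)=C/CO | intermediate
10 | tert-butyl{[(3S,6E)-8-chloro-6-methyl-3-(prop-1-en-2-yl)oct-6-en-1-yl]oxy}dimethylsilane | CC(C)(C)[Si](C)(C)OCC[C@@H](C(C)=C)CC/C(C)=C/CCl | intermediate
11 | tert-butyldimethyl{[(3S,6E)-6-methyl-8-(phenylsulfonyl)-3-(prop-1-en-2-yl)oct-6-en-1-yl]oxy}silane | CC(C)(C)[Si](C)(C)OCC[C@@H](C(C)=C)CC/C(C)=C/CS(=O)(=O)c1ccccc1 | intermediate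
12 | (3S,6E)-6-methyl-8-(phenylsulfonyl)-3-(prop-1-en-2-yl)oct-6-en-1-ol | OCC[C@@H](C(C)=C)CC/C(C)=C/CS(=O)(=O)c1ccccc1 | intermediate
13 | (3S,6E)-6-methyl-8-(phenylsulfonyl)-3-(prop-1-en-2-yl)oct-6-enal | O=CC[C@@H](C(C)=C)CC/C(C)=C/CS(=O)(=O)c1ccccc1 | intermediate
14 | 3-[(tert-butyldimethylsilyl)oxy]propanal | CC(C)(C)[Si](C)(C)OCCC=O | starting material
15 | 1,1,1,3,3,3-hexafluoropropan-2-yl acrylate | C=CC(=O)OC(C(F)(F)F)C(F)(F)F | starting material
16 | 1,1,1,3,3,3-hexafluoropropan-2-yl (3R)-5-[(tert-butyldimethylsilyl)oxy]-3-hydroxy-2-methylidenepentanoate | C=C(C(=O)OC(C(F)(F)F)C(F)(F)F)[C@H](O)CCO[Si](C)(C)C(C)(C)C | intermediate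
17 | (3R)-5-[(tert-butyldimethylsilyl)oxy]-2-methylidenepentane-1,3-diol | C=C(CO)[C@H](O)CCO[Si](C)(C)C(C)(C)C | intermediate
18 | tert-butyl{2-[(2S,4R)-2-(4-methoxyphenyl)-5-methylidene-1,3-dioxan-4-yl]ethoxy}dimethylsilane | C=C1CO[C@H](c2ccc(OC)cc2)O[C@@H]1CCO[Si](C)(C)C(C)(C)C | intermediate
19 | 2-[(2S,4R)-2-(4-methoxyphenyl)-5-methylidene-1,3-dioxan-4-yl]ethanol | C=C1CO[C@H](c2ccc(OC)cc2)O[C@@H]1CCO | intermediate
20 | (2S,4R)-4-(2-iodoethyl)-2-(4-methoxyphenyl)-5-methylidene-1,3-dioxane | C=C1CO[C@H](c2ccc(OC)cc2)O[C@@H]1CCI | intermediate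
21 | methyl (triphenylphosphoranylidene)acetate | COC(=O)C=P(c1ccccc1)(c1ccccc1)c1ccccc1 | starting material
22 | {(2RS)-1-methoxy-4-[(2S,4R)-2-(4-methoxyphenyl)-5-methylidene-1,3-dioxan-4-yl]-1-oxobutan-2-yl}triphenylphosphonium iodide | C=C1CO[C@H](c2ccc(OC)cc2)O[C@@H]1CCC(C(=O)OC)[P+](c3ccccc3)(c4ccccc4)c5ccccc5.[I-] | intermediate
23 | methyl 4-[(2S,4R)-2-(4-methoxyphenyl)-5-methylidene-1,3-dioxan-4-yl]-2-(triphenylphosphoranylidene)butanoate | C=C1CO[C@H](c2ccc(OC)cc2)O[C@@H]1CCC(C(=O)OC)=P(c3ccccc3)(c4ccccc4)c5ccccc5 | intermediate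
24 | (2R,3R,6E)-2-(anilinooxy)-6-methyl-8-(phenylsulfonyl)-3-(prop-1-en-2-yl)oct-6-enal | O=C[C@H](ONc1ccccc1)[C@@H](C(C)=C)CC/C(C)=C/CS(=O)(=O)c2ccccc2 | intermediate
25 | methyl (2E,4S,5R,8E)-4-(anilinooxy)-2-{2-[(2S,4R)-2-(4-methoxyphenyl)-5-methylidene-1,3-dioxan-4-yl]ethyl}-8-methyl-10-(phenylsulfonyl)-5-(prop-1-en-2-yl)deca-2,8-dienoate | C=C1CO[C@H](c2ccc(OC)cc2)O[C@@H]1CC/C(C(=O)OC)=C\[C@H](ONc3ccccc3)[C@@H](C(C)=C)CC/C(C)=C/CS(=O)(=O)c4ccccc4 | intermediate
26 | methyl (2E,4S,5R,8E)-4-hydroxy-2-{2-[(2S,4R)-2-(4-methoxyphenyl)-5-methylidene-1,3-dioxan-4-yl]ethyl}-8-methyl-10-(phenylsulfonyl)-5-(prop-1-en-2-yl)deca-2,8-dienoate | C=C1CO[C@H](c2ccc(OC)cc2)O[C@@H]1CC/C(C(=O)OC)=C\[C@H](O)[C@@H](C(C)=C)CC/C(C)=C/CS(=O)(=O)c3ccccc3 | intermediate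
27 | (2E,4S,5R,8E)-2-{2-[(2S,4R)-2-(4-methoxyphenyl)-5-methylidene-1,3-dioxan-4-yl]ethyl}-8-methyl-10-(phenylsulfonyl)-5-(prop-1-en-2-yl)deca-2,8-diene-1,4-diol | C=C1CO[C@H](c2ccc(OC)cc2)O[C@@H]1CC/C(CO)=C\[C@H](O)[C@@H](C(C)=C)CC/C(C)=C/CS(=O)(=O)c3ccccc3 | intermediate
28 | (2E,4S,5R,8E)-1,4-bis[(tert-butyldimethylsilyl)oxy]-2-{2-[(2S,4R)-2-(4-methoxyphenyl)-5-methylidene-1,3-dioxan-4-yl]ethyl}-8-methyl-10-(phenylsulfonyl)-5-(prop-1-en-2-yl)deca-2,8-diene | C=C1CO[C@H](c2ccc(OC)cc2)O[C@@H]1CC/C(CO[Si](C)(C)C(C)(C)C)=C\[C@H](O[Si](C)(C)C(C)(C)C)[C@@H](C(C)=C)CC/C(C)=C/CS(=O)(=O)c3ccccc3 | intermediate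
29 | (3R,6E,8S,9R,12E)-8-[(tert-butyldimethylsilyl)oxy]-6-{[(tert-butyldimethylsilyl)oxy]methyl}-3-[(4-methoxybenzyl)oxy]-12-methyl-2-methylidene-14-(phenylsulfonyl)-9-(prop-1-en-2-yl)tetradeca-6,12-dien-1-ol | OCC(=C)[C@H](OCc1ccc(OC)cc1)CC/C(CO[Si](C)(C)C(C)(C)C)=C\[C@H](O[Si](C)(C)C(C)(C)C)[C@@H](C(C)=C)CC/C(C)=C/CS(=O)(=O)c2ccccc2 | intermediate
30 | seco bromide: (3R,6E,8S,9R,12E)-1-bromo-8-[(tert-butyldimethylsilyl)oxy]-6-{[(tert-butyldimethylsilyl)oxy]methyl}-3-[(4-methoxybenzyl)oxy]-12-methyl-2-methylidene-14-(phenylsulfonyl)-9-(prop-1-en-2-yl)tetradeca-6,12-diene | BrCC(=C)[C@H](OCc1ccc(OC)cc1)CC/C(CO[Si](C)(C)C(C)(C)C)=C\[C@H](O[Si](C)(C)C(C)(C)C)[C@@H](C(C)=C)CC/C(C)=C/CS(=O)(=O)c2ccccc2 | intermediate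
31 | (1R,2S,3E,7R,10RS,11E)-2,18-bis[(tert-butyldimethylsilyl)oxy]-7-[(4-methoxybenzyl)oxy]-10-(phenylsulfonyl)cembra-3,8(19),11,15-tetraene | C=C1CC(S(=O)(=O)c2ccccc2)/C=C(\C)CC[C@H](C(=C)C)[C@@H](O[Si](C)(C)C(C)(C)C)/C=C(/CO[Si](C)(C)C(C)(C)C)CC[C@H]1OCc3ccc(OC)cc3 | intermediate
32 | (1R,2S,3E,7R,11E)-2,18-bis[(tert-butyldimethylsilyl)oxy]-7-[(4-methoxybenzyl)oxy]cembra-3,8(19),11,15-tetraene | C=C1CC/C=C(\C)CC[C@H](C(=C)C)[C@@H](O[Si](C)(C)C(C)(C)C)/C=C(/CO[Si](C)(C)C(C)(C)C)CC[C@H]1OCc2ccc(OC)cc2 | intermediate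
33 | (1R,2S,3E,7R,11E)-7-[(4-methoxybenzyl)oxy]cembra-3,8(19),11,15-tetraene-2,18-diol | C=C1CC/C=C(\C)CC[C@H](C(=C)C)[C@@H](O)/C=C(/CO)CC[C@H]1OCc2ccc(OC)cc2 | intermediate
34 | (1R,2S,3E,7R,11E)-7-[(4-methoxybenzyl)oxy]cembra-3,8(19),11,15-tetraene-2,18-diyl diacetate | C=C1CC/C=C(\C)CC[C@H](C(=C)C)[C@@H](OC(C)=O)/C=C(/COC(C)=O)CC[C@H]1OCc2ccc(OC)cc2 | intermediate
35 | (1R,2S,3E,7R,11E)-7-hydroxycembra-3,8(19),11,15-tetraene-2,18-diyl diacetate (CNP0077636.1) | C=C1CC/C=C(\C)CC[C@H](C(=C)C)[C@@H](OC(C)=O)/C=C(/COC(C)=O)CC[C@H]1O | target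

Total step count: 25. Longest linear sequence: 19 steps (steps 1–8, then 15–25); steps 9–14 form the second branch.

Steps most likely to fail

Step 21. Intermolecular alkylation (oligomerisation) or proton transfer between chains may outrun ring closure, and some γ-alkylation of the allyl anion is possible. The fallback sets out from 29 and comes back at 32, reversing the polarity of the C9–C10 bond formation and bypassing 31. Oxidative desulfonylation of 29 (LiN(SiMe3)2, 2.2 equiv, THF, −78 °C, then Me3SiOOSiMe3) would turn the C10 sulfonyl carbanion into the aldehyde and give the seco hydroxy enal F1. Appel bromination (CBr4, PPh3) gives the seco bromo enal F2. Intramolecular Nozaki–Hiyama allylation with CrCl2 (divalent chromium) in THF at high dilution joins C9 to the C10 carbonyl; the allylchromium unit again has equivalent termini, and the product is the macrocyclic C10 carbinol F3 as an epimer mixture. Acetylation (Ac2O, pyridine, DMAP) gives the C10 acetate F4. Palladium-catalysed hydride displacement of the allylic acetate (Pd(PPh3)4, LiBHEt3, THF, 0 °C) passes through the same π-allyl intermediate as step 22, so hydride attack at C10 should give 32.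

Step 15. The α-aminoxy aldehyde may epimerise or oligomerise before the hindered α-substituted ylide has reacted, and the neighbouring C1 centre may erode the face selectivity of the oxygenation. The fallback sets out from 13 and comes back at 27, replacing the labile intermediate by an isolable one. Enamine-catalysed α-benzoyloxylation of 13 with dibenzoyl peroxide and (R)-α,α-diphenylprolinol trimethylsilyl ether (THF, 0 °C) works by steric shielding, which is why the R catalyst is needed for the same face as L-proline; it would give the α-benzoyloxy aldehyde F5, which can be purified. Wittig olefination with 23 (toluene, 40 °C) gives the benzoate enoate F6. i-Bu2AlH (THF, −78 → −40 °C) then removes the benzoate and reduces the ester in one operation to give 27, so the separate N–O cleavage is no longer needed.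

Step 9. Conversion of the unbranched β-silyloxy aldehyde may be slow, a second aldehyde molecule may be captured as a dioxanone, and the enantioselectivity may be insufficient. The fallback sets out from 14 and comes back at 17, setting C7 by epoxidation instead. Wittig olefination of 14 with ethyl 2-(triphenylphosphoranylidene)propanoate (CH2Cl2, rt) gives the E-enoate F7, and i-Bu2AlH reduction gives the E-allylic alcohol F8. Sharpless asymmetric epoxidation (Ti(Oi-Pr)4, D-(−)-diethyl tartrate, t-BuOOH, 4 Å sieves, CH2Cl2, −20 °C) gives the (2R,3R)-epoxy alcohol F9. Base-induced epoxide-to-allylic-alcohol isomerisation with diethylaluminium 2,2,6,6-tetramethylpiperidide (toluene, 0 °C) removes a proton from the C2 methyl group and breaks the C2–O bond; the C3–O bond is untouched, so the carbinol configuration is retained and the product is 17.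

Further compounds
F1 | step 21 | seco hydroxy enal: (2E,6R,7S,8E,12R)-7-[(tert-butyldimethylsilyl)oxy]-9-{[(tert-butyldimethylsilyl)oxy]methyl}-14-hydroxy-12-[(4-methoxybenzyl)oxy]-3-methyl-13-methylidene-6-(prop-1-en-2-yl)tetradeca-2,8-dienal | OCC(=C)[C@H](OCc1ccc(OC)cc1)CC/C(CO[Si](C)(C)C(C)(C)C)=C\[C@H](O[Si](C)(C)C(C)(C)C)[C@@H](C(C)=C)CC/C(C)=C/C=O
F2 | step 21 | seco bromo enal: 14-bromo analogue of F1 | BrCC(=C)[C@H](OCc1ccc(OC)cc1)CC/C(CO[Si](C)(C)C(C)(C)C)=C\[C@H](O[Si](C)(C)C(C)(C)C)[C@@H](C(C)=C)CC/C(C)=C/C=O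
F3 | step 21 | (1R,2S,3E,7R,10RS,11E)-2,18-bis[(tert-butyldimethylsilyl)oxy]-7-[(4-methoxybenzyl)oxy]cembra-3,8(19),11,15-tetraen-10-ol | C=C1CC(O)/C=C(\C)CC[C@H](C(=C)C)[C@@H](O[Si](C)(C)C(C)(C)C)/C=C(/CO[Si](C)(C)C(C)(C)C)CC[C@H]1OCc2ccc(OC)cc2
F4 | step 21 | (1R,2S,3E,7R,10RS,11E)-2,18-bis[(tert-butyldimethylsilyl)oxy]-7-[(4-methoxybenzyl)oxy]cembra-3,8(19),11,15-tetraen-10-yl acetate | C=C1CC(OC(C)=O)/C=C(\C)CC[C@H](C(=C)C)[C@@H](O[Si](C)(C)C(C)(C)C)/C=C(/CO[Si](C)(C)C(C)(C)C)CC[C@H]1OCc2ccc(OC)cc2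
F5 | step 15 | (2R,3R,6E)-6-methyl-1-oxo-8-(phenylsulfonyl)-3-(prop-1-en-2-yl)oct-6-en-2-yl benzoate | O=C[C@H](OC(=O)c1ccccc1)[C@@H](C(C)=C)CC/C(C)=C/CS(=O)(=O)c2ccccc2
F6 | step 15 | methyl (2E,4S,5R,8E)-4-(benzoyloxy)-2-{2-[(2S,4R)-2-(4-methoxyphenyl)-5-methylidene-1,3-dioxan-4-yl]ethyl}-8-methyl-10-(phenylsulfonyl)-5-(prop-1-en-2-yl)deca-2,8-dienoate | C=C1CO[C@H](c2ccc(OC)cc2)O[C@@H]1CC/C(C(=O)OC)=C\[C@H](OC(=O)c3ccccc3)[C@@H](C(C)=C)CC/C(C)=C/CS(=O)(=O)c4ccccc4
F7 | step 9 | ethyl (2E)-5-[(tert-butyldimethylsilyl)oxy]-2-methylpent-2-enoate | CCOC(=O)/C(C)=C/CCO[Si](C)(C)C(C)(C)C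
F8 | step 9 | (2E)-5-[(tert-butyldimethylsilyl)oxy]-2-methylpent-2-en-1-ol | OC/C(C)=C/CCO[Si](C)(C)C(C)(C)C
F9 | step 9 | [(2R,3R)-3-{2-[(tert-butyldimethylsilyl)oxy]ethyl}-2-methyloxiran-2-yl]methanol | OC[C@@]1(C)O[C@@H]1CCO[Si](C)(C)C(C)(C)C
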